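Watch two clocks as the temperature of these flasks goes up: the time over which monomer in chains is made, and the lifetime it then has before it turns into over-reaction product.

| flask | free monomer | transfer agent | initiator | temperature | remark | time |
|---|---|---|---|---|---|---|
| midnight | 2 M | 0.60 M | 80 mM | 30 °C | run made earlier |  |
| dusk | 2 M | 0.60 M | 180 mM | 50 °C | run made earlier |  |
| gamma | 2.0 M | 0.600 M | 120 mM | 35 °C |  | 4.0 d |
| beta | 2.0 M | 0.600 M | 120 mM | 50 °C |  | 4.0 d |
| delta | 2.0 M | 0.600 M | 120 mM | 65 °C |  | 4.0 d |
| zeta | 2.0 M | 0.600 M | 120 mM |  | at 35 °C until 3.0 d, from then on at 65 °C | 4.0 d |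

midnight run (percent of the free monomer charged)

| time / d | monomer in chains / % | over-reaction product / % |
|---|---|---|
| 0.208 | 2.8 | 0.2 |
| 0.333 | 4.7 | 0.3 |
| 0.417 | 5.9 | 0.5 |
| 0.625 | 9.2 | 0 |
| 1.04 | 13.2 | 1.3 |
| 1.67 | 16.1 | 3.4 |
| 2.50 | 17.6 | 6.4 |

dusk run (percent of the free monomer charged)

| time / h | monomer in chains / % | over-reaction product / % |
|---|---|---|
| 2.50 | 16.7 | 2.2 |
| 4.00 | 20.8 | 4.0 |
| 5.00 | 20.8 | 5.4 |
| 8.00 | 21.3 | 11.7 |
| 12.0 | 17.4 | 18.5 |
| 20.0 | 10.9 | 29.2 |
| 30.0 | 4.7 | 35.8 |

(readings scatter by 0.5 percentage points)



- the flask with the highest share of monomer in chains in all that became monomer in chains or over-reaction product ("all alike" if they lie within 1.5 percentage points) (gamma / beta / delta / zeta / all alike)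
- share of monomer in chains in all that became monomer in chains or over-reaction product, gamma
- share of monomer in chains in all that became monomer in chains or over-reaction product, beta
- share of monomer in chains in all that became monomer in chains or over-reaction product, delta
- share of monomer in chains in all that became monomer in chains or over-reaction product, zeta

First ask how fast chains are lost. Late in the midnight run, over-reaction product grows by a fraction 0.215 d⁻¹ of the chains present, and at the end of the dusk run the chains fall at 2.02 d⁻¹. Take both as first-order constants, as readings with their scatter. Spread the logarithm evenly over temperature: that gives 0.376 d⁻¹ at 35 °C and 10.8 d⁻¹ at 65 °C, so a chain unit in gamma lasts 2.66 d.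

Next ask how long making lasts. The rate at which chains and product together grow fades at 0.645 d⁻¹ in the midnight run and 3.36 d⁻¹ in the dusk run; initiator differs there too, and 120 mM lies between. Spread the same way, gamma makes chains for about 1.03 d, less than the lifetime. So in gamma, by this reckoning, making gives way to loss well inside the 4.0 d.

Then ask how old the chains are at the reading. Treat them as born together at the end of one making time, and count the lifetimes they sit through until the reading, adding the stretches where the temperature changes: this age count, the share being about e to its negative, is 1.12 for gamma, a share near 32.6%. Beta reaches 7.47, delta 42.5 and zeta 11.6, each well above gamma, so by this count gamma leads.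

The forecast names gamma, with 32% for gamma, 0.02% for beta, 0% for delta and 0.001% for zeta, and says of these last flasks that “the chains are essentially all converted”.

The flasks give gamma as the highest, with 32.6% for gamma, 0.135% for beta, 0.00758% for delta and 0.0409% for zeta.

    free monomer + initiator → living end + monomer in chains (k = 0.320 M⁻¹ h⁻¹, Ea = 84.0 kJ mol⁻¹)
    free monomer + living end → monomer in chains + living end, rate k2*[living end]*[free monomer] (k = 1.50 M⁻¹ h⁻¹, Ea = 56.0 kJ mol⁻¹)
    living end + transfer agent → dead chain (kL = 0.0660 M⁻¹ h⁻¹, Ea = 85.0 kJ mol⁻¹)
    2 free monomer → self-condensation product (k = 0.140 M⁻¹ h⁻¹, Ea = 75.0 kJ mol⁻¹)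
    monomer in chains → over-reaction product (k = 0.0870 h⁻¹, Ea = 97.0 kJ mol⁻¹)
    (constants at 50 °C)

Now read zeta earlier, at 2.5 d, before its change of temperature. The flask is still at 35 °C, so take the gamma count 1.12 and subtract the lifetimes not yet sat through: 0.554, a share near 57.5%. That flask holds 18.2% monomer in chains beside 16.1% over-reaction product, a share of 52.9%.

The runs come from a simulation for substances that don't exist; noise was put on by code.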